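**Plan**

- Retrosynthesis: the two phenolic O–H groups are traced back to benzyl ethers. The aryl–carbonyl bond C1–C7 and the acyl–oxygen bond C7–O(docosyl) are then cut together, leaving an aryl bromide, carbon monoxide and 1-docosanol. Last, the two O–CH2Ph bonds are cut back to 3-bromocatechol.
- Enabling feature: ester carbon C7 is the only carbon outside the benzene ring and the chain. It is bonded to ring carbon C1 and to the oxygen of the C22 chain, so it can be delivered as CO between a C1–Br bond and the alcohol O–H.
- Forward order: the benzene ring is bought with the 1-bromo-2,3-dioxygen pattern in place and no ring is formed. Benzylation comes first, then the chain is joined through CO in one operation, then the phenols are unmasked.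
- Stereochemistry: the target has no stereocentre and no stereogenic double bond. It is achiral, so there is no configuration to set or protect.

Key step: step 2

Assumption: step 1 consumes two equivalents of benzyl bromide, so the first is entered as reactant 2 and the second as an atom-adding reagent. The half-reacted mono-ethers of steps 1 and 3 (regioisomeric mixtures that converge on one product) and the catalyst-bound palladium species of step 2 are treated as transient and are not numbered.

**Route**

Step 1
Reactants: 1 3-bromocatechol (3-bromobenzene-1,2-diol); 2 benzyl bromide
Product: 3 1,2-bis(benzyloxy)-3-bromobenzene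
Conditions: BnBr (2.4 equiv in total), K2CO3 (3 equiv), DMF, N2, 60 °C
Reagents that add atoms: benzyl bromide (compound 2, second equivalent), BrCc1ccccc1
Why: Twofold Williamson ether synthesis, in which the carbonate-generated phenoxides displace bromide from two molecules of the benzylic halide by SN2, with a polar aprotic solvent and excess halide driving the slower second alkylation at the oxygen flanked by bromine.

Step 2
Reactants: 3 1,2-bis(benzyloxy)-3-bromobenzene; 4 carbon monoxide; 5 1-docosanol
Product: 6 docosyl 2,3-bis(benzyloxy)benzoate
Conditions: Pd(OAc)2 (3 mol%), Xantphos (4 mol%), K3PO4 (3 equiv), 5 (1.2 equiv), CO (1 atm, balloon), toluene, 100 °C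
Reagents that add atoms: none
Why: Pd(0)–Xantphos should add oxidatively to the C1–Br bond of 3, CO then coordinates and inserts into the aryl–palladium bond to give an aroylpalladium(II) bromide, and phosphate-assisted attack of docosanol on this acyl complex releases ester 6 and returns Pd(0), so that the C1–C7 and C7–O bonds form in one catalytic cycle. The closest known reaction type is the Heck-type alkoxycarbonylation of aryl bromides with CO and an alcohol at atmospheric pressure using a wide-bite-angle bisphosphine. No ring is closed and no stereocentre is created. The step needs chemoselectivity for alcoholysis of the acyl complex over direct C–O etherification and over hydrodebromination, which is secured by keeping the solution saturated with CO so that insertion outruns alkoxide exchange at arylpalladium, and by the wide bite angle of Xantphos, which tolerates the ortho-benzyloxy group and favours the acyl pathway. Regiochemistry is not in question because the carbonyl can only enter where the bromine sits, and the benzyl ethers keep the catechol oxygens from chelating palladium or competing as O-nucleophiles.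

Step 3
Reactants: 6 docosyl 2,3-bis(benzyloxy)benzoate
Product: 7 Gentiside J (docosyl 2,3-dihydroxybenzoate)
Conditions: H2 (1 atm), 10% Pd/C, THF–EtOAc, 30 °C
Reagents that add atoms: none
Why: Heterogeneous catalytic hydrogenolysis of benzyl aryl ethers cleaves both benzylic C–O bonds to toluene under neutral conditions that leave the alkyl ester, the saturated chain and the arene untouched.

**Compound list**

1 | 3-bromocatechol (3-bromobenzene-1,2-diol) | Oc1cccc(Br)c1O | starting material
2 | benzyl bromide | BrCc1ccccc1 | starting material
3 | 1,2-bis(benzyloxy)-3-bromobenzene | Brc1cccc(OCc2ccccc2)c1OCc1ccccc1 | intermediate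
4 | carbon monoxide | [C-]#[O+] | starting material
5 | 1-docosanol | CCCCCCCCCCCCCCCCCCCCCCO | starting material
6 | docosyl 2,3-bis(benzyloxy)benzoate | CCCCCCCCCCCCCCCCCCCCCCOC(=O)c1cccc(OCc2ccccc2)c1OCc1ccccc1 | intermediate
7 | Gentiside J (docosyl 2,3-dihydroxybenzoate) | CCCCCCCCCCCCCCCCCCCCCCOC(=O)c1cccc(O)c1O | target

**Step count**

Total steps: 3. Longest linear sequence: 3 steps (1 → 3 → 6 → 7).

**Steps most likely to fail**

Step 2. Oxidative addition into the electron-rich C1–Br bond next to a benzyloxy group may be slow under CO, so the catalyst could aggregate to palladium black before turnover. A palladium docosyloxide could also undergo β-hydride elimination and cause hydrodebromination. The fallback sets out from 3 and forms the two bonds separately. Bromine–lithium exchange with n-BuLi in THF at −78 °C should give 2,3-bis(benzyloxy)phenyllithium F1, which is quenched cold with dry CO2 and acidified with aqueous HCl to 2,3-bis(benzyloxy)benzoic acid F2. Steglich esterification of this acid with 5 (DCC, cat. DMAP, CH2Cl2, rt) comes back to the route at 6.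

Step 1. The second alkylation, at the oxygen wedged between bromine and the first benzyloxy group, may stall, and the catecholate may be oxidised by air in basic DMF. The fallback sets out from 1 and replaces the two intermolecular alkylations by one base-free ketalisation whose second C–O bond closes intramolecularly. Heating with dichlorodiphenylmethane (neat, 170 °C) should tie both oxygens into 4-bromo-2,2-diphenyl-1,3-benzodioxole F3. The same carbonylation with 4 and 5 (Pd(OAc)2, Xantphos, K3PO4, toluene, 100 °C) should give docosyl 2,2-diphenyl-1,3-benzodioxole-4-carboxylate F4. Hydrogenolysis of the diphenylmethylene ketal (H2, Pd(OH)2/C, THF) comes back to the route at 7.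

Step 3. The waxy C22 ester may be poorly soluble and adsorb on the carbon support, leaving debenzylation incomplete, and the liberated catechol may oxidise during filtration in air. The fallback sets out from 6 and uses Lewis-acid ether cleavage instead of hydrogenation. BCl3 with pentamethylbenzene as benzyl-cation scavenger in CH2Cl2 at −78 °C should remove both benzyl groups while the primary alkyl ester survives. It arrives directly at 7 and makes no compound outside the list (F0).

**Further compounds**

F1 | step 2 | 2,3-bis(benzyloxy)phenyllithium | [Li]c1cccc(OCc2ccccc2)c1OCc1ccccc1
F2 | step 2 | 2,3-bis(benzyloxy)benzoic acid | OC(=O)c1cccc(OCc2ccccc2)c1OCc1ccccc1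
F3 | step 1 | 4-bromo-2,2-diphenyl-1,3-benzodioxole | Brc1cccc2OC(c3ccccc3)(c3ccccc3)Oc12
F4 | step 1 | docosyl 2,2-diphenyl-1,3-benzodioxole-4-carboxylate | CCCCCCCCCCCCCCCCCCCCCCOC(=O)c1cccc2OC(c3ccccc3)(c3ccccc3)Oc12
F0 | step 3 | none | none
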